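**Plan**
- The C13=C14 alkene is cut first (E-selective Wittig, the CH2OH carried as CO2Et). This gives the lactol of (+)-ambreinolide (decalin half) and an α-alkylated stabilised ylide that carries the (S)-methylidenecyclohexane ring.
- Ambreinolide is then cut at C4–C5, C9–C10 and C8–O. Ring A (C1–C5, C10) has the gem-dimethyl carbon C4 next to the ring-fusion C5–H and the methyl-bearing C10, which is the pattern left when C4 shifts from C10 to C5. Ring A is therefore made from a 1,2,2-trimethylcyclopentane (C10, C1–C4) with C5 as an exocyclic carbinol.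
- Forward: cyclopentane from camphoric acid; chain attached by ketone-enolate allylation; then one cascade makes ring A by ring expansion and ring B plus the δ-lactone by cation–olefin closure; lactol; Wittig union; ester reduction.
- Stereochemistry: C10 of the precursor from (1S,3R)-camphoric acid; C5 from a CBS reduction (inverted in the shift); C9 and C8 from the E-alkene by anti addition; the left-ring centre by lipase resolution; the alkene geometry from the stabilised ylide.

Key step: step 9

Assumption: the decalin half is numbered as a labdane (ring A = C1–C5, C10; ring B = C5–C10; chain C11–C12–C13 on C9; C14 bears CH2OH), and the lipase of step 14 is chosen as one that acetylates the (R)-enantiomer of 20 faster.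

**Route**

Step 1
Reactants: 1 (1S,3R)-camphoric acid
Product: 2 (1S,5R)-1,8,8-trimethyl-3-oxabicyclo[3.2.1]octane-2,4-dione (camphoric anhydride)
Conditions: Ac2O, 140 °C
Reagents that add atoms: none
Why: Dehydration of the cis-1,3-diacid to its cyclic anhydride (anhydride formation) leaves both stereocentres untouched.

Step 2
Reactants: 2 camphoric anhydride
Product: 4 (1S)-1,2,2-trimethylcyclopentane-1-carboxylic acid, via thiohydroxamate ester 3 (not isolated)
Conditions: N-hydroxypyridine-2-thione, Et3N, DMAP (cat.), CH2Cl2, 25 °C, dark; then t-BuSH, hν (tungsten lamp), 25 °C; aq. HCl work-up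
Reagents that add atoms: none
Why: The thiohydroxamic acid should open the anhydride at the less hindered secondary acyl carbon, and Barton reductive decarboxylation (radical chain with t-BuSH) then removes that carboxyl while the quaternary stereocentre stays intact.

Step 3
Reactants: 4 (1S)-1,2,2-trimethylcyclopentane-1-carboxylic acid
Product: 5 1-[(1S)-1,2,2-trimethylcyclopentyl]ethan-1-one
Conditions: MeLi (3 equiv), Et2O, 0 → 25 °C; poured into cold aq. NH4Cl
Reagents that add atoms: methyllithium, [Li]C
Why: Addition of MeLi to the lithium carboxylate gives a dilithium gem-diolate that collapses to the methyl ketone only on work-up (ketone synthesis from a carboxylic acid and an organolithium), and the hindered centre disfavours over-addition.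

Step 4
Reactants: 6 tert-butyl acetate; 7 1-bromo-3-methylbut-2-ene (prenyl bromide)
Product: 8 tert-butyl 5-methylhex-4-enoate
Conditions: LiN(i-Pr)2, THF, −78 °C; then 7, −78 → 0 °C
Reagents that add atoms: none
Why: SN2 alkylation of the lithium ester enolate with a primary allylic bromide (ester enolate alkylation).

Step 5
Reactants: 8 tert-butyl 5-methylhex-4-enoate
Product: 9 tert-butyl (4E)-6-hydroxy-5-methylhex-4-enoate
Conditions: SeO2 (cat.), t-BuOOH, CH2Cl2, 0 → 25 °C
Reagents that add atoms: tert-butyl hydroperoxide, CC(C)(C)OO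
Why: Allylic oxidation with SeO2 (ene reaction, then [2,3]-sigmatropic shift) attacks the methyl group trans to the chain of a trisubstituted alkene and should give the E-allylic alcohol.

Step 6
Reactants: 9 tert-butyl (4E)-6-hydroxy-5-methylhex-4-enoate
Product: 10 tert-butyl (4E)-6-bromo-5-methylhex-4-enoate
Conditions: CBr4, PPh3, CH2Cl2, 0 °C
Reagents that add atoms: carbon tetrabromide, BrC(Br)(Br)Br
Why: Appel bromination of the primary allylic alcohol at low temperature should proceed without allylic transposition or loss of the E geometry.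

Step 7
Reactants: 5 1-[(1S)-1,2,2-trimethylcyclopentyl]ethan-1-one; 10 tert-butyl (4E)-6-bromo-5-methylhex-4-enoate
Product: 11 tert-butyl (4E)-5-methyl-8-oxo-8-[(1S)-1,2,2-trimethylcyclopentyl]oct-4-enoate
Conditions: 5, LiN(i-Pr)2, THF, −78 °C; then 10, DMPU, −78 → −20 °C
Reagents that add atoms: none
Why: The ketone can enolise only at its methyl group (the other α-carbon is quaternary), so kinetic enolate formation and SN2 allylation (ketone enolate alkylation) attach the chain and carry the E-alkene over unchanged.

Step 8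
Reactants: 11 tert-butyl (4E)-5-methyl-8-oxo-8-[(1S)-1,2,2-trimethylcyclopentyl]oct-4-enoate
Product: 12 tert-butyl (4E,8S)-8-hydroxy-5-methyl-8-[(1S)-1,2,2-trimethylcyclopentyl]oct-4-enoate
Conditions: (R)-2-methyl-CBS-oxazaborolidine (cat.), catecholborane, toluene, −78 → −20 °C
Reagents that add atoms: none
Why: Corey–Bakshi–Shibata reduction, in which the oxazaborolidine tells the tertiary alkyl group from the CH2 chain and the (R)-catalyst should deliver hydride to give the (S)-carbinol under reagent control, while catecholborane spares the alkene and the ester.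

Step 9
Reactants: 12 tert-butyl (4E,8S)-8-hydroxy-5-methyl-8-[(1S)-1,2,2-trimethylcyclopentyl]oct-4-enoate
Product: 14 (+)-ambreinolide [δ-lactone of (5S,8R,9R,10S)-8-hydroxy-14,15,16-trinorlabdan-13-oic acid], via secondary triflate 13 (not isolated)
Conditions: Tf2O, 2,6-di-tert-butyl-4-methylpyridine, CH2Cl2, −78 → 0 °C
Reagents that add atoms: none
Why: Proposed new method: the secondary neopentyl-type triflate 13 should ionise only with participation of the anti-periplanar ring bond C10–C4, so that the quaternary carbon C4 shifts from C10 to C5 (Wagner–Meerwein ring expansion of the cyclopentane to the six-membered ring A); the tertiary C10 cation is then captured by the E-trisubstituted C8=C9 alkene and the C8 cation by the ester carbonyl oxygen, with loss of isobutene. The closest known reaction types are the solvolytic ring expansion of cyclopentylcarbinyl sulfonates and the acid-promoted cyclisation of monocyclic farnesylacetic acids to ambreinolide, which passes through the same C10 cation. Ring A closes by the 1,2-alkyl shift, ring B by a 6-endo-trig cation–olefin closure through a chair, and the lactone by 6-endo attack of the carbonyl oxygen on C8. C5 is set by inversion at the carbinol carbon (configuration from step 8); C10 by attack of C9 anti to the departing C4, which the (1S) configuration of the cyclopentane and the chair both direct to the trans ring fusion; C9 by the E geometry of the alkene; and C8 by anti addition across it (equatorial oxygen). The step needs migration of C4 in preference to C1 or the methyl group, which the higher migratory aptitude of the quaternary carbon should secure, and it needs cyclisation to outrun proton loss from the C10 cation, which the hindered non-nucleophilic pyridine buffer and the low temperature favour.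

Step 10
Reactants: 14 (+)-ambreinolide
Product: 15 ambreinolide lactol (8α,13-epoxy-14,15,16-trinorlabdan-13-ol, mixture of anomers)
Conditions: i-Bu2AlH (1.1 equiv), CH2Cl2, −78 °C; aqueous work-up
Reagents that add atoms: none
Why: Partial reduction of a δ-lactone with i-Bu2AlH at −78 °C should stop at the lactol because the tetrahedral aluminium alkoxide is stable until work-up.

Step 11
Reactants: 16 3-methylcyclohex-2-en-1-one; 17 ethyl iodoacetate
Product: 18 ethyl (±)-2-(2,2-dimethyl-6-oxocyclohexyl)acetate
Conditions: Me2CuLi (from MeLi and CuI), Et2O, 0 °C; then 17, HMPA, THF, −30 → 25 °C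
Reagents that add atoms: lithium dimethylcuprate, [Li+].C[Cu-]C
Why: Conjugate addition of the cuprate makes the gem-dimethyl carbon and a regiodefined enolate that is alkylated in the same flask at C2 (tandem conjugate addition–enolate alkylation), giving the racemic ketone.

Step 12
Reactants: 18 ethyl (±)-2-(2,2-dimethyl-6-oxocyclohexyl)acetate
Product: 19 ethyl (±)-2-(2,2-dimethyl-6-methylidenecyclohexyl)acetate
Conditions: Zn, CH2Br2, TiCl4, THF/CH2Cl2, 0 → 25 °C
Reagents that add atoms: dibromomethane, BrCBr
Why: Takai–Lombardo methylenation is non-basic, tolerates hindered ketones and should leave the ester untouched.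

Step 13
Reactants: 19 ethyl (±)-2-(2,2-dimethyl-6-methylidenecyclohexyl)acetate
Product: 20 (±)-2-(2,2-dimethyl-6-methylidenecyclohexyl)ethan-1-ol
Conditions: LiAlH4, Et2O, 0 °C
Reagents that add atoms: none
Why: Hydride reduction of the ester to the primary alcohol leaves the 1,1-disubstituted alkene alone.

Step 14
Reactants: 20 (±)-2-(2,2-dimethyl-6-methylidenecyclohexyl)ethan-1-ol
Product: 21 2-[(1S)-2,2-dimethyl-6-methylidenecyclohexyl]ethan-1-ol
Conditions: lipase (immobilised; panel hit that leaves 21 unreacted), vinyl acetate, t-BuOMe, 25 °C, stopped beyond half conversion; chromatography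
Reagents that add atoms: none
Why: Lipase-catalysed kinetic resolution by irreversible acyl transfer should, with the enzyme selected, acetylate the (R)-alcohol faster, so that running past half conversion leaves the (S)-alcohol, which is separated from the acetate.

Step 15
Reactants: 21 2-[(1S)-2,2-dimethyl-6-methylidenecyclohexyl]ethan-1-ol
Product: 22 (2S)-2-(2-iodoethyl)-1,1-dimethyl-3-methylidenecyclohexane
Conditions: PPh3, I2, imidazole, CH2Cl2, 0 → 25 °C
Reagents that add atoms: iodine, [I][I]
Why: Appel-type iodination is an SN2 displacement at the primary carbon under neutral conditions, so the allylic stereocentre and the exocyclic alkene should not be touched.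

Step 16
Reactants: 22 (2S)-2-(2-iodoethyl)-1,1-dimethyl-3-methylidenecyclohexane; 23 ethyl (triphenyl-λ5-phosphanylidene)acetate
Product: 25 ethyl 4-[(1S)-2,2-dimethyl-6-methylidenecyclohexyl]-2-(triphenyl-λ5-phosphanylidene)butanoate, via phosphonium iodide 24 (not isolated)
Conditions: 23 (2.2 equiv), MeCN, 80 °C; precipitated salt filtered off
Reagents that add atoms: none
Why: C-alkylation of the stabilised ylide by the primary iodide gives a phosphonium salt that the second equivalent of ylide deprotonates (transylidation) to the α-substituted stabilised ylide.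

Step 17
Reactants: 15 ambreinolide lactol; 25 ethyl 4-[(1S)-2,2-dimethyl-6-methylidenecyclohexyl]-2-(triphenyl-λ5-phosphanylidene)butanoate
Product: 26 ethyl (2E)-2-{2-[(1S)-2,2-dimethyl-6-methylidenecyclohexyl]ethyl}-5-[(1R,2R,4aS,8aS)-2-hydroxy-2,5,5,8a-tetramethyldecahydronaphthalen-1-yl]pent-2-enoate
Conditions: toluene, PhCO2H (cat.), 100 °C
Reagents that add atoms: none
Why: Wittig olefination of the open hydroxy-aldehyde form of the lactol with an α-substituted stabilised ylide should give the E-enoate (ester trans to the C12 chain), which is the geometry of the target, under neutral conditions that do not promote oxa-Michael closure.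

Step 18
Reactants: 26 the E-enoate
Product: 27 (1R,2R,4aS,8aS)-1-{(3E)-6-[(1S)-2,2-dimethyl-6-methylidenecyclohexyl]-4-(hydroxymethyl)hex-3-en-1-yl}-2,5,5,8a-tetramethyldecahydronaphthalen-2-ol (target)
Conditions: i-Bu2AlH (3.5 equiv), CH2Cl2, −78 → 0 °C
Reagents that add atoms: none
Why: 1,2-Reduction of the α,β-unsaturated ester by i-Bu2AlH should give the allylic alcohol with the alkene geometry unchanged, the tertiary hydroxyl and the exocyclic alkene being inert.

**Compound list**

1 | (1S,3R)-camphoric acid | OC(=O)[C@@]1(C)CC[C@@H](C(=O)O)C1(C)C | starting material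
2 | (1S,5R)-1,8,8-trimethyl-3-oxabicyclo[3.2.1]octane-2,4-dione (camphoric anhydride) | O=C1OC(=O)[C@@]2(C)CC[C@@H]1C2(C)C | intermediate
3 | (1S,3R)-1,2,2-trimethyl-3-{[(2-thioxopyridin-1(2H)-yl)oxy]carbonyl}cyclopentane-1-carboxylic acid (thiohydroxamate ester, not isolated) | OC(=O)[C@@]1(C)CC[C@@H](C(=O)ON2C=CC=CC2=S)C1(C)C | intermediate
4 | (1S)-1,2,2-trimethylcyclopentane-1-carboxylic acid | OC(=O)[C@@]1(C)CCCC1(C)C | intermediate
5 | 1-[(1S)-1,2,2-trimethylcyclopentyl]ethan-1-one | CC(=O)[C@@]1(C)CCCC1(C)C | intermediate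
6 | tert-butyl acetate | CC(=O)OC(C)(C)C | starting material
7 | 1-bromo-3-methylbut-2-ene | CC(C)=CCBr | starting material
8 | tert-butyl 5-methylhex-4-enoate | CC(C)=CCCC(=O)OC(C)(C)C | intermediate
9 | tert-butyl (4E)-6-hydroxy-5-methylhex-4-enoate | OC/C(C)=C/CCC(=O)OC(C)(C)C | intermediate
10 | tert-butyl (4E)-6-bromo-5-methylhex-4-enoate | BrC/C(C)=C/CCC(=O)OC(C)(C)C | intermediate
11 | tert-butyl (4E)-5-methyl-8-oxo-8-[(1S)-1,2,2-trimethylcyclopentyl]oct-4-enoate | CC(C)(C)OC(=O)CC/C=C(\C)CCC(=O)[C@@]1(C)CCCC1(C)C | intermediate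
12 | tert-butyl (4E,8S)-8-hydroxy-5-methyl-8-[(1S)-1,2,2-trimethylcyclopentyl]oct-4-enoate | CC(C)(C)OC(=O)CC/C=C(\C)CC[C@H](O)[C@@]1(C)CCCC1(C)C | intermediate
13 | tert-butyl (4E,8S)-5-methyl-8-[(trifluoromethylsulfonyl)oxy]-8-[(1S)-1,2,2-trimethylcyclopentyl]oct-4-enoate (not isolated) | CC(C)(C)OC(=O)CC/C=C(\C)CC[C@H](OS(=O)(=O)C(F)(F)F)[C@@]1(C)CCCC1(C)C | intermediate
14 | (+)-ambreinolide, δ-lactone of (5S,8R,9R,10S)-8-hydroxy-14,15,16-trinorlabdan-13-oic acid | O=C1CC[C@@H]2[C@@]3(C)CCCC(C)(C)[C@@H]3CC[C@@]2(C)O1 | intermediate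
15 | ambreinolide lactol (anomeric mixture) | OC1CC[C@@H]2[C@@]3(C)CCCC(C)(C)[C@@H]3CC[C@@]2(C)O1 | intermediate
16 | 3-methylcyclohex-2-en-1-one | CC1=CC(=O)CCC1 | starting material
17 | ethyl iodoacetate | CCOC(=O)CI | starting material
18 | ethyl (±)-2-(2,2-dimethyl-6-oxocyclohexyl)acetate | CCOC(=O)CC1C(=O)CCCC1(C)C | intermediate
19 | ethyl (±)-2-(2,2-dimethyl-6-methylidenecyclohexyl)acetate | CCOC(=O)CC1C(=C)CCCC1(C)C | intermediate
20 | (±)-2-(2,2-dimethyl-6-methylidenecyclohexyl)ethan-1-ol | OCCC1C(=C)CCCC1(C)C | intermediate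
21 | 2-[(1S)-2,2-dimethyl-6-methylidenecyclohexyl]ethan-1-ol | OCC[C@@H]1C(=C)CCCC1(C)C | intermediate
22 | (2S)-2-(2-iodoethyl)-1,1-dimethyl-3-methylidenecyclohexane | ICC[C@@H]1C(=C)CCCC1(C)C | intermediate
23 | ethyl (triphenyl-λ5-phosphanylidene)acetate | CCOC(=O)C=P(c1ccccc1)(c1ccccc1)c1ccccc1 | starting material
24 | {4-[(1S)-2,2-dimethyl-6-methylidenecyclohexyl]-1-ethoxy-1-oxobutan-2-yl}triphenylphosphonium iodide (not isolated) | CCOC(=O)C(CC[C@@H]1C(=C)CCCC1(C)C)[P+](c1ccccc1)(c1ccccc1)c1ccccc1.[I-] | intermediate
25 | ethyl 4-[(1S)-2,2-dimethyl-6-methylidenecyclohexyl]-2-(triphenyl-λ5-phosphanylidene)butanoate | CCOC(=O)C(CC[C@@H]1C(=C)CCCC1(C)C)=P(c1ccccc1)(c1ccccc1)c1ccccc1 | intermediate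
26 | ethyl (2E)-2-{2-[(1S)-2,2-dimethyl-6-methylidenecyclohexyl]ethyl}-5-[(1R,2R,4aS,8aS)-2-hydroxy-2,5,5,8a-tetramethyldecahydronaphthalen-1-yl]pent-2-enoate | C=C1CCCC(C)(C)[C@@H]1CC/C(=C\CC[C@@H]1[C@@]2(C)CCCC(C)(C)[C@@H]2CC[C@@]1(C)O)C(=O)OCC | intermediate
27 | (1R,2R,4aS,8aS)-1-{(3E)-6-[(1S)-2,2-dimethyl-6-methylidenecyclohexyl]-4-(hydroxymethyl)hex-3-en-1-yl}-2,5,5,8a-tetramethyldecahydronaphthalen-2-ol | C=C1CCCC(C)(C)[C@@H]1CC/C(=C\CC[C@@H]1[C@@]2(C)CCCC(C)(C)[C@@H]2CC[C@@]1(C)O)CO | target

**Step count and risks**

Total step count: 18. Longest linear sequence: 9 steps (steps 1, 2, 3, 7, 8, 9, 10, 17, 18).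

Steps most likely to fail:

1. Step 9 (the new cascade). The C10 cation may lose a proton before the alkene captures it, a ring bond other than C10–C4 may migrate, or ring B may close to the cis-fused isomer. The fallback sets out from 12 and comes back at 14, and separates the ring expansion from the bicyclisation using known reaction types. Mesylation of 12 (MsCl, Et3N, CH2Cl2) should give tert-butyl (4E,8S)-5-methyl-8-[(methylsulfonyl)oxy]-8-[(1S)-1,2,2-trimethylcyclopentyl]oct-4-enoate F1. Solvolysis of F1 in CF3CH2OH with 2,6-lutidine at 60 °C is a Wagner–Meerwein ring expansion ended by loss of a proton from C1, and should give tert-butyl (4E)-5-methyl-7-[(1S)-2,6,6-trimethylcyclohex-2-en-1-yl]hept-4-enoate F2, in which ring A already has its final size and C5 keeps its configuration. Treatment of F2 with ClSO3H in 2-nitropropane at −78 °C, the established superacid cyclisation of monocyclic trienoic acids and esters, should regenerate the C10 cation by protonation of the ring alkene and close ring B and the lactone to 14. Any tetrasubstituted alkene isomer formed in the elimination would lower the enantiomeric purity and is removed beforehand.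

2. Step 14. Enantiomer discrimination by the lipase may be weak for a stereocentre two atoms away from the hydroxyl group. The fallback sets out from 19 and comes back at 21, and replaces the enzymatic resolution by separation of covalent diastereomers. Saponification of 19 (LiOH, THF/H2O) should give (±)-2-(2,2-dimethyl-6-methylidenecyclohexyl)acetic acid F3. Activation with t-BuCOCl/Et3N and acylation of the lithium salt of (S)-4-benzyloxazolidin-2-one should give two imides, separated by chromatography or crystallisation: (4S)-4-benzyl-3-{[(1S)-2,2-dimethyl-6-methylidenecyclohexyl]acetyl}-1,3-oxazolidin-2-one F4 and (4S)-4-benzyl-3-{[(1R)-2,2-dimethyl-6-methylidenecyclohexyl]acetyl}-1,3-oxazolidin-2-one F5. Reduction of F4 with LiBH4 (THF, 0 °C) should give 21.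

3. Step 17. The tertiary lactol may hold too little of the open hydroxy-aldehyde form for the hindered ylide to react at a useful rate, or the freed tertiary hydroxyl may add to the enoate in a conjugate fashion. The fallback sets out from 14 and comes back at 26, and uses an open-chain, protected aldehyde instead of the lactol. Opening of 14 with Me(MeO)NH·HCl/Me3Al should give N-methoxy-N-methyl-3-[(1R,2R,4aS,8aS)-2-hydroxy-2,5,5,8a-tetramethyldecahydronaphthalen-1-yl]propanamide F6. Silylation (Et3SiOTf, 2,6-lutidine) should give its triethylsilyl ether F7. Reduction with i-Bu2AlH at −78 °C should give 3-[(1R,2R,4aS,8aS)-2,5,5,8a-tetramethyl-2-(triethylsilyloxy)decahydronaphthalen-1-yl]propanal F8. Wittig reaction of F8 with 25 (toluene, 80 °C) should give the silyl-protected E-enoate F9. Removal of the silyl group (HF·pyridine, THF) should give 26.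

Further compounds
F1 | step 9 | tert-butyl (4E,8S)-5-methyl-8-[(methylsulfonyl)oxy]-8-[(1S)-1,2,2-trimethylcyclopentyl]oct-4-enoate | CC(C)(C)OC(=O)CC/C=C(\C)CC[C@H](OS(C)(=O)=O)[C@@]1(C)CCCC1(C)C
F2 | step 9 | tert-butyl (4E)-5-methyl-7-[(1S)-2,6,6-trimethylcyclohex-2-en-1-yl]hept-4-enoate | CC(C)(C)OC(=O)CC/C=C(\C)CC[C@@H]1C(C)=CCCC1(C)C
F3 | step 14 | (±)-2-(2,2-dimethyl-6-methylidenecyclohexyl)acetic acid | OC(=O)CC1C(=C)CCCC1(C)C
F4 | step 14 | (4S)-4-benzyl-3-{[(1S)-2,2-dimethyl-6-methylidenecyclohexyl]acetyl}-1,3-oxazolidin-2-one | O=C(C[C@@H]1C(=C)CCCC1(C)C)N1[C@@H](Cc2ccccc2)COC1=O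
F5 | step 14 | (4S)-4-benzyl-3-{[(1R)-2,2-dimethyl-6-methylidenecyclohexyl]acetyl}-1,3-oxazolidin-2-one | O=C(C[C@H]1C(=C)CCCC1(C)C)N1[C@@H](Cc2ccccc2)COC1=O
F6 | step 17 | N-methoxy-N-methyl-3-[(1R,2R,4aS,8aS)-2-hydroxy-2,5,5,8a-tetramethyldecahydronaphthalen-1-yl]propanamide | CON(C)C(=O)CC[C@@H]1[C@@]2(C)CCCC(C)(C)[C@@H]2CC[C@@]1(C)O
F7 | step 17 | N-methoxy-N-methyl-3-[(1R,2R,4aS,8aS)-2,5,5,8a-tetramethyl-2-(triethylsilyloxy)decahydronaphthalen-1-yl]propanamide | CON(C)C(=O)CC[C@@H]1[C@@]2(C)CCCC(C)(C)[C@@H]2CC[C@@]1(C)O[Si](CC)(CC)CC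
F8 | step 17 | 3-[(1R,2R,4aS,8aS)-2,5,5,8a-tetramethyl-2-(triethylsilyloxy)decahydronaphthalen-1-yl]propanal | O=CCC[C@@H]1[C@@]2(C)CCCC(C)(C)[C@@H]2CC[C@@]1(C)O[Si](CC)(CC)CC
F9 | step 17 | ethyl (2E)-2-{2-[(1S)-2,2-dimethyl-6-methylidenecyclohexyl]ethyl}-5-[(1R,2R,4aS,8aS)-2,5,5,8a-tetramethyl-2-(triethylsilyloxy)decahydronaphthalen-1-yl]pent-2-enoate | C=C1CCCC(C)(C)[C@@H]1CC/C(=C\CC[C@@H]1[C@@]2(C)CCCC(C)(C)[C@@H]2CC[C@@]1(C)O[Si](CC)(CC)CC)C(=O)OCC
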